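The south run, the south-east run and the flask each hold 66 µM of added ligand, while the enzyme charged is 17.0 µM, 37.5 µM and 25.0 µM, so added ligand exceeds enzyme in each.

| flask | substrate | enzyme | added ligand | remark |
|---|---|---|---|---|
| south | 0.050 M | 0.034 mol% | 66 µM | run made earlier |
| south-east | 0.050 M | 0.075 mol% | 66 µM | run made earlier |
| flask | 0.050 M | 0.05 mol% | 66 µM |  |

| run | time / h | target / % |
|---|---|---|
| south | 1.00 | 0.8 |
| south | 3.00 | 2.4 |
| south | 5.00 | 3.7 |
| south | 8.00 | 5.6 |
| south-east | 0.667 | 1.7 |
| south-east | 1.33 | 3.0 |
| south-east | 3.00 | 8.0 |
| south-east | 8.00 | 19.3 |

(scatter of a reading: 0.3 percentage points)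

1. apparent order in enzyme when 20% of the substrate are converted (percent change of the rate of making target for one percent more enzyme charged)
2. factor on the rate of making target when 20% of the substrate are converted if enzyme is charged twice over

Two of us read these runs differently. The first holds that rate follows a power of the enzyme. At 8.00 h, target in the south-east run is 3.45 times that in the south run, for 2.21 times the enzyme. The secant order, the logarithm of the first ratio over that of the second, is 1.56. The flask lies between the runs, so this view carries the number over. Charging enzyme twice over then gives a factor of 2.96.

I hold a different view, and it is an assumption: added ligand holds enzyme tightly, one to one, in an idle complex, an off-cycle form. What counts then is the spare ligand, added ligand charged minus enzyme charged, 41.0 µM in the flask. Free enzyme goes as enzyme charged over spare ligand. So the order is ligand charged over spare ligand, 1.61 for the flask. Between the runs this rule asks for a ratio of 3.79, higher than the reading. The two orders agree, so we part on the doubling. There spare ligand shrinks to 16.0 µM, and my factor becomes 5.13.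

The forecast carries a secant order over, reasoning that “this secant order applies there directly”, and gives an order of 1.5 and a factor of 2.7.

The simulation gives an order of 1.6 and a factor of 4.24.

    substrate + enzyme ⇌ starting complex (K = 8.83 M⁻¹, k = 30700 M⁻¹ min⁻¹)
    starting complex → enzyme + target (k = 47.3 min⁻¹)
    enzyme + added ligand ⇌ idle complex, settled at all times (K = 1.10 × 10⁶ M⁻¹)

The factor lies below my 5.13 and above the power view's 2.96. The power view keeps its region between the two runs, where its order of 1.56 stands beside the flask's 1.6, but the doubled charge of 50.0 µM lies beyond south-east's 37.5 µM. In the flask at 8.00 h, added ligand stands at 63.2% of its charge, 41.7 µM beside the spare 41.0 µM, and idle complex holds 97.1% of the catalyst, and 97.5% at 80.0 h. This binding is a part of the reason for the raised order: the flask without it gives 1.0 instead of 1.6.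

(The readings are simulated with made-up constants, noise included.)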